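**Assumption:** the SMILES is read as (5S,8R), with the 5-(5-phenylpentyl) and 8-OMe groups cis on the carbocycle; methyl 2-methoxy-3-oxobutanoate is taken as a catalogue reagent.

## Retrosynthetic overview

1. The N‑methoxy‑4‑pyridone is unmasked last from a 4‑O‑acyl tetrahydroquinoline N‑oxide: methylate the N‑oxide oxygen, then remove the acyl group.
2. Both stereocentres (C5, C8) come from one enantioselective, carbocycle‑selective syn hydrogenation of a flat, achiral 5,8‑disubstituted quinoline (key dearomatization).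
3. The quinoline comes from O‑acylation of a 4‑quinolone, made by Conrad–Limpach annulation of a 2,5‑disubstituted aniline with a 2‑methoxyacetoacetate.
4. The aniline comes from 5‑bromo‑2‑methoxyaniline and 5‑phenylpent‑1‑ene by B‑alkyl Suzuki coupling.
5. Ring order: benzene ring purchased → pyridone ring annulated → benzene ring reduced to the cyclohexene ring.

## Route

**Step 1**
Reactants: 1, 5‑bromo‑2‑methoxyaniline; 2, 5‑phenylpent‑1‑ene
Product: 3, 2‑methoxy‑5‑(5‑phenylpentyl)aniline
Conditions: 2, 9‑BBN, THF, rt; then 1, Pd(dppf)Cl2 (3 mol%), aq. K3PO4, THF/DMF, 65 °C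
Reagents that add atoms: none (9‑BBN delivers only H)
Why: Anti‑Markovnikov hydroboration followed by B‑alkyl Suzuki–Miyaura coupling joins the primary alkyl chain to the aryl bromide and tolerates the free aniline.

**Step 2**
Reactants: 3, 2‑methoxy‑5‑(5‑phenylpentyl)aniline; 4, methyl 2‑methoxy‑3‑oxobutanoate
Product: 5, 3,8‑dimethoxy‑2‑methyl‑5‑(5‑phenylpentyl)quinolin‑4(1H)‑one
Conditions: (i) cat. p‑TsOH, PhMe, Dean–Stark, reflux; (ii) concentrate, add to Ph2O, 250 °C, 20 min
Reagents that add atoms: none
Why: Conrad–Limpach synthesis (β‑anilinoacrylate formation, then thermal cyclization with loss of MeOH) can only close at the single free ortho position, which places the alkyl at C5 and the OMe at C8.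

**Step 3**
Reactants: 5, 3,8‑dimethoxy‑2‑methyl‑5‑(5‑phenylpentyl)quinolin‑4(1H)‑one
Product: 6, ethyl 3,8‑dimethoxy‑2‑methyl‑5‑(5‑phenylpentyl)quinolin‑4‑yl carbonate
Conditions: NaH, THF, 0 °C; ClCO2Et, rt
Reagents that add atoms: ethyl chloroformate, CCOC(=O)Cl
Why: O‑acylation of the quinolone anion (N is blocked by 2‑Me and 8‑OMe) locks the fully aromatic quinoline tautomer and masks the C4 oxygen for the later N‑oxide chemistry.

**Step 4 (key step)**
Reactants: 6, ethyl 3,8‑dimethoxy‑2‑methyl‑5‑(5‑phenylpentyl)quinolin‑4‑yl carbonate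
Product: 7, ethyl (5S,8R)‑3,8‑dimethoxy‑2‑methyl‑5‑(5‑phenylpentyl)‑5,6,7,8‑tetrahydroquinolin‑4‑yl carbonate (5,8‑cis)
Conditions: H2 (50 atm), Ru(η3‑methallyl)2(cod) (5 mol%), PhTRAP (5.5 mol%), EtOAc, 80 °C (no base; ligand used as whichever antipode delivers (5S,8R)‑7, to be confirmed on the first run)
Reagents that add atoms: none (H2 only)
Why: Proposed new method: the closest known reaction is Ru/trans‑chelating bisphosphine asymmetric hydrogenation of 8‑substituted quinolines at the carbocycle, here extended to a 5,8‑disubstituted substrate. The fully substituted, carbonate‑deactivated pyridine ring and the isolated phenyl ring should resist reduction while the fused benzo ring is reduced; delivery of both H2 molecules to one arene face gives the 5,8‑cis relationship, and the chiral ligand selects the face to set (5S,8R).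

**Step 5**
Reactants: 7, ethyl (5S,8R)‑3,8‑dimethoxy‑2‑methyl‑5‑(5‑phenylpentyl)‑5,6,7,8‑tetrahydroquinolin‑4‑yl carbonate
Product: 8, (5S,8R)‑4‑[(ethoxycarbonyl)oxy]‑3,8‑dimethoxy‑2‑methyl‑5‑(5‑phenylpentyl)‑5,6,7,8‑tetrahydroquinoline 1‑oxide
Conditions: mCPBA (1.5 equiv), CH2Cl2, 0 °C → rt; use promptly
Reagents that add atoms: mCPBA, OOC(=O)c1cccc(Cl)c1 (adds one O)
Why: Peracid N‑oxidation of the pyridine is the only available oxidation (4‑quinolyl carbonates are known to survive it), and neither stereocentre is touched.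

**Step 6**
Reactants: 8, (5S,8R)‑4‑[(ethoxycarbonyl)oxy]‑3,8‑dimethoxy‑2‑methyl‑5‑(5‑phenylpentyl)‑5,6,7,8‑tetrahydroquinoline 1‑oxide
Product: 9, Waltherione H, (5S,8R)‑1,3,8‑trimethoxy‑2‑methyl‑5‑(5‑phenylpentyl)‑5,6,7,8‑tetrahydroquinolin‑4(1H)‑one
Conditions: MeOTf (1.1 equiv), CH2Cl2, 0 °C → rt; then MeOH, NaHCO3, rt
Reagents that add atoms: methyl triflate, COS(=O)(=O)C(F)(F)F (adds CH3)
Why: O‑methylation of the N‑oxide gives an N‑methoxypyridinium whose 4‑carbonate is an activated acyl donor, so methanolysis releases the neutral N‑methoxy‑4‑pyridone; because the C4 oxygen stays masked until after methylation, the methyl can only go on the N–O oxygen, and no stereocentre is affected.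

## Compound list

1 | 5‑bromo‑2‑methoxyaniline | COc1ccc(Br)cc1N | starting material
2 | 5‑phenylpent‑1‑ene | C=CCCCc1ccccc1 | starting material
3 | 2‑methoxy‑5‑(5‑phenylpentyl)aniline | COc1ccc(CCCCCc2ccccc2)cc1N | intermediate
4 | methyl 2‑methoxy‑3‑oxobutanoate | COC(C(C)=O)C(=O)OC | starting material
5 | 3,8‑dimethoxy‑2‑methyl‑5‑(5‑phenylpentyl)quinolin‑4(1H)‑one | COc1c(C)[nH]c2c(OC)ccc(CCCCCc3ccccc3)c2c1=O | intermediate
6 | ethyl 3,8‑dimethoxy‑2‑methyl‑5‑(5‑phenylpentyl)quinolin‑4‑yl carbonate | CCOC(=O)Oc1c(OC)c(C)nc2c(OC)ccc(CCCCCc3ccccc3)c12 | intermediate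
7 | ethyl (5S,8R)‑3,8‑dimethoxy‑2‑methyl‑5‑(5‑phenylpentyl)‑5,6,7,8‑tetrahydroquinolin‑4‑yl carbonate | COc1c(C)nc2c(c1OC(=O)OCC)[C@@H](CCCCCc1ccccc1)CC[C@H]2OC | intermediate
8 | (5S,8R)‑4‑[(ethoxycarbonyl)oxy]‑3,8‑dimethoxy‑2‑methyl‑5‑(5‑phenylpentyl)‑5,6,7,8‑tetrahydroquinoline 1‑oxide | COc1c(C)[n+]([O-])c2c(c1OC(=O)OCC)[C@@H](CCCCCc1ccccc1)CC[C@H]2OC | intermediate
9 | Waltherione H, (5S,8R)‑1,3,8‑trimethoxy‑2‑methyl‑5‑(5‑phenylpentyl)‑5,6,7,8‑tetrahydroquinolin‑4(1H)‑one | COc1c(C)n(OC)c2c(c1=O)[C@@H](CCCCCc1ccccc1)CC[C@H]2OC | target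

## Summary

Total steps: 6. Longest linear sequence: 6 (from compound 1).

Steps most likely to fail:

1. **Step 4** (no precedent for this substitution pattern; possible low conversion, eroded cis selectivity or ee, inhibition by N,O‑chelation of the 8‑methoxyquinoline, loss of the 8‑OMe). Fallback: abandon arene reduction; set C5 by Cu/phosphoramidite asymmetric conjugate addition of the 5‑phenylpentyl organometallic to cyclohex‑2‑enone, annulate the pyridone onto the chiral cyclohexanone, then introduce C8 oxygen and reduce to the cis alcohol before O‑methylation.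
2. **Step 6** (the N‑methoxypyridinium is base‑sensitive at the 2‑methyl and C8–H positions; the carbonate in 8 could migrate to the N–O oxygen before methylation). Fallback: reverse the order — cleave the carbonate first (K2CO3, MeOH) to the 1‑hydroxy‑4‑pyridone, then O‑alkylate the ambident anion (MeI, K2CO3, DMF) and separate the N‑OMe pyridone from any 4‑OMe N‑oxide isomer.
3. **Step 2** (competing anilide formation, and a 250 °C cyclization ortho to the alkyl group with an α‑methoxy ketoester). Fallback: build the quinolone by Camps cyclization instead — Sugasawa ortho‑acylation of 3 with methoxyacetonitrile (BCl3/AlCl3), N‑acetylation, then base‑mediated ring closure to 5.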